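The route rests on cutting the terminal dihydrobenzofuran (ring C fused to the O1–C2–C3 unit that carries ring D) at O1–C7a and C3–C3a. The key step makes both bonds in one palladium-catalysed operation: the enolate of the deoxybenzoin ring D–CH2–CO–(4-methoxyphenyl) is C-arylated and then O-arylated by 1,3-dibromo-2-iodo-5-methoxybenzene. It exploits the three contiguous carbons C4, C3a and C7a of ring C, which are Br, I, Br in the mirror-symmetric trihalide, so either bromine closes the furan and the other stays at C4 as the handle for the next unit. The flat benzofuran is then dearomatised to the trans-dihydrobenzofuran, and the annulation/reduction pair is repeated for rings B and A.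

Key step: step 3

Remark (labels and one assumption): ring D is the 3,5-dioxygenated phenyl ring; rings C, B and A are the benzo rings of dihydrobenzofuran units 3, 2 and 1 (unit 1 carries the stilbene); locants are benzofuran locants of the unit named; U3 = (2R,3R)-3-(3,5-dimethoxyphenyl)-6-methoxy-2-(4-methoxyphenyl)-2,3-dihydro-1-benzofuran-4-yl and U2 = (2S,3S)-6-methoxy-2-(4-methoxyphenyl)-3-(U3)-2,3-dihydro-1-benzofuran-4-yl; it is assumed that 2,3-trans is the thermodynamic arrangement in each unit, since C2 (a p-methoxybenzylic ether carbon) can equilibrate under acid and C3 cannot.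

Step 1
Reactants: 1 2,6-dibromo-4-methoxyaniline
Product: 2 1,3-dibromo-2-iodo-5-methoxybenzene
Conditions: NaNO2, H2SO4, AcOH/H2O, 0 °C; then KI, H2O, 0 °C to rt
Reagents that add atoms: potassium iodide, [K+].[I-]
Why: Sandmeyer-type iododediazoniation, in which iodide displaces N2 from the arenediazonium salt without copper and leaves the two flanking bromines untouched.

Step 2
Reactants: 3 1-bromo-3,5-dimethoxybenzene; 4 1-(4-methoxyphenyl)ethan-1-one
Product: 5 2-(3,5-dimethoxyphenyl)-1-(4-methoxyphenyl)ethan-1-one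
Conditions: Pd2(dba)3 (1 mol%), Xantphos (2.4 mol%), NaOtBu, THF, 70 °C (4 in excess)
Reagents that add atoms: none
Why: Palladium-catalysed ketone alpha-arylation (Buchwald–Hartwig type), where the wide-bite-angle ligand and the excess of methyl ketone should favour mono-arylation.

Step 3
Reactants: 5 2-(3,5-dimethoxyphenyl)-1-(4-methoxyphenyl)ethan-1-one; 2 1,3-dibromo-2-iodo-5-methoxybenzene
Product: 7 4-bromo-3-(3,5-dimethoxyphenyl)-6-methoxy-2-(4-methoxyphenyl)-1-benzofuran, via alpha-aryl ketone 6 (not isolated)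
Conditions: Pd2(dba)3 (2.5 mol%), DPEphos (6 mol%), Cs2CO3 (3 equiv), toluene, 110 °C
Reagents that add atoms: none
Why: Zerovalent palladium inserts into the C–I bond of 2 (far weaker than C–Br) and the caesium enolate of 5 is C-arylated (C3–C3a bond) to give 6, whose more acidic enolate then undergoes oxidative addition at one of the two equivalent ortho C–Br bonds and C–O reductive elimination from a six-membered oxapalladacycle (O1–C7a bond). The closest known reaction type is the palladium-catalysed tandem enolate alpha-arylation/O-arylation of benzyl ketones with ortho-dihaloarenes to 2,3-disubstituted benzofurans. The furan ring is closed in the second event as an intramolecular enolate O-arylation (five-membered ring, formally a 5-exo attack of oxygen on the palladium-bearing aryl carbon). No stereocentre is formed here, because C2 and C3 are sp2 and become stereogenic only in step 4. The step needs C–I before C–Br selectivity, which bond strength secures, and it must stop after one annulation, which is secured because either bromine gives the same product 7 and the surviving C4–Br is flanked by the new C3 aryl group and meets only the hindered enolate of 5 used in stoichiometric amount.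

Step 4
Reactants: 7 4-bromo-3-(3,5-dimethoxyphenyl)-6-methoxy-2-(4-methoxyphenyl)-1-benzofuran
Product: 8 racemic trans-4-bromo-3-(3,5-dimethoxyphenyl)-6-methoxy-2-(4-methoxyphenyl)-2,3-dihydro-1-benzofuran
Conditions: Et3SiH (1.5 equiv), CF3CO2H, CH2Cl2, 0 °C to rt
Reagents that add atoms: none
Why: Ionic hydrogenation, in which protonation at C3 gives the 2-aryl oxocarbenium ion and Et3SiH delivers hydride to C2; the 2,3-trans relationship is the thermodynamic one and is reached because the p-methoxybenzylic C2–O bond ionises reversibly in the acid, while nothing controls the absolute sense, so the product is racemic.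

Step 5
Reactants: 8 racemic trans-4-bromo-3-(3,5-dimethoxyphenyl)-6-methoxy-2-(4-methoxyphenyl)-2,3-dihydro-1-benzofuran
Product: 9 (2R,3R)-4-bromo-3-(3,5-dimethoxyphenyl)-6-methoxy-2-(4-methoxyphenyl)-2,3-dihydro-1-benzofuran
Conditions: preparative SFC, amylose tris(3,5-dimethylphenylcarbamate) phase, CO2/MeOH
Reagents that add atoms: none
Why: Resolution on a chiral stationary phase sets the absolute configuration of unit 3; the (2R,3R) enantiomer is kept, its configuration can be confirmed by anomalous X-ray dispersion of bromine, and the other enantiomer can be returned to 7 by DDQ dehydrogenation.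

Step 6
Reactants: 9 (2R,3R)-4-bromo-3-(3,5-dimethoxyphenyl)-6-methoxy-2-(4-methoxyphenyl)-2,3-dihydro-1-benzofuran; 4 1-(4-methoxyphenyl)ethan-1-one
Product: 10 1-(4-methoxyphenyl)-2-(U3)ethan-1-one
Conditions: Pd(OAc)2 (3 mol%), XPhos (6 mol%), K3PO4, toluene, 100 °C (4 in excess)
Reagents that add atoms: none
Why: Ketone alpha-arylation as in step 2 with a weaker base, under which C2 and C3 carry no hydrogen acidic enough to be removed and should keep their configuration.

Step 7
Reactants: 10 1-(4-methoxyphenyl)-2-(U3)ethan-1-one; 2 1,3-dibromo-2-iodo-5-methoxybenzene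
Product: 12 4-bromo-6-methoxy-2-(4-methoxyphenyl)-3-(U3)-1-benzofuran, via alpha-aryl ketone 11 (not isolated)
Conditions: Pd2(dba)3 (5 mol%), DPEphos (12 mol%), Cs2CO3 (3 equiv), toluene, 110 °C
Reagents that add atoms: none
Why: The same tandem enolate C-arylation/O-arylation as in step 3, now on the ring-C benzyl ketone, with the stereocentres of unit 3 remote from the reacting atoms and stable to carbonate.

Step 8
Reactants: 12 4-bromo-6-methoxy-2-(4-methoxyphenyl)-3-(U3)-1-benzofuran
Product: 13 (2S,3S)-4-bromo-6-methoxy-2-(4-methoxyphenyl)-3-(U3)-2,3-dihydro-1-benzofuran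
Conditions: Et3SiH (1.5 equiv), CF3CO2H, CH2Cl2, 0 °C; silica gel chromatography
Reagents that add atoms: none
Why: Ionic hydrogenation as in step 4, where trans in unit 2 is thermodynamic but the face of C3 protonation depends on the conformation about the hindered ring C–benzofuran axis and is not reliably biased, so both C3 epimers are expected and the (2S,3S) diastereomer is separated from the (2R,3R) one by chromatography.

Step 9
Reactants: 13 (2S,3S)-4-bromo-6-methoxy-2-(4-methoxyphenyl)-3-(U3)-2,3-dihydro-1-benzofuran; 4 1-(4-methoxyphenyl)ethan-1-one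
Product: 14 1-(4-methoxyphenyl)-2-(U2)ethan-1-one
Conditions: Pd(OAc)2 (3 mol%), XPhos (6 mol%), K3PO4, toluene, 100 °C (4 in excess)
Reagents that add atoms: none
Why: Ketone alpha-arylation as in step 6, which should leave the four existing stereocentres untouched.

Step 10
Reactants: 14 1-(4-methoxyphenyl)-2-(U2)ethan-1-one; 2 1,3-dibromo-2-iodo-5-methoxybenzene
Product: 16 4-bromo-6-methoxy-2-(4-methoxyphenyl)-3-(U2)-1-benzofuran, via alpha-aryl ketone 15 (not isolated)
Conditions: Pd2(dba)3 (5 mol%), DPEphos (12 mol%), Cs2CO3 (3 equiv), toluene, 110 °C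
Reagents that add atoms: none
Why: Third use of the tandem enolate C-arylation/O-arylation, which builds ring A and its furan and leaves C4–Br for the stilbene.

Step 11
Reactants: 16 4-bromo-6-methoxy-2-(4-methoxyphenyl)-3-(U2)-1-benzofuran
Product: 17 (2R,3R)-4-bromo-6-methoxy-2-(4-methoxyphenyl)-3-(U2)-2,3-dihydro-1-benzofuran
Conditions: Et3SiH (1.5 equiv), CF3CO2H, CH2Cl2, 0 °C; silica gel chromatography
Reagents that add atoms: none
Why: Ionic hydrogenation as in step 8, with trans in unit 1 thermodynamic and the C3 configuration again not reliably controlled by the substrate, so the (2R,3R) diastereomer is separated from its (2S,3S) epimer.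

Step 12
Reactants: 17 (2R,3R)-4-bromo-6-methoxy-2-(4-methoxyphenyl)-3-(U2)-2,3-dihydro-1-benzofuran; 18 [(E)-2-(4-methoxyphenyl)ethenyl]boronic acid
Product: 19 (2R,3R)-6-methoxy-2-(4-methoxyphenyl)-4-[(E)-2-(4-methoxyphenyl)ethenyl]-3-(U2)-2,3-dihydro-1-benzofuran (nona-O-methyl miyabenol A)
Conditions: PdCl2(dppf) (5 mol%), K2CO3, 1,4-dioxane/H2O, 90 °C
Reagents that add atoms: none
Why: Suzuki–Miyaura coupling of the aryl bromide with the alkenylboronic acid, which should transfer the alkene with retention of its E geometry and touch no stereocentre.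

Step 13
Reactants: 19 nona-O-methyl miyabenol A
Product: 20 miyabenol A
Conditions: BBr3 (excess), CH2Cl2, −78 °C to rt; then MeOH/H2O
Reagents that add atoms: none
Why: Lewis-acid cleavage of the nine aryl methyl ethers (bromide attacks methyl of the boron-bound ether), in which C3 centres are not touched and C2 centres can only equilibrate towards the trans arrangement already in place.

Compound list
1 | 2,6-dibromo-4-methoxyaniline | COc1cc(Br)c(N)c(Br)c1 | starting material
2 | 1,3-dibromo-2-iodo-5-methoxybenzene | COc1cc(Br)c(I)c(Br)c1 | intermediate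
3 | 1-bromo-3,5-dimethoxybenzene | COc1cc(Br)cc(OC)c1 | starting material
4 | 1-(4-methoxyphenyl)ethan-1-one | CC(=O)c1ccc(OC)cc1 | starting material
5 | 2-(3,5-dimethoxyphenyl)-1-(4-methoxyphenyl)ethan-1-one | COc1ccc(cc1)C(=O)Cc1cc(OC)cc(OC)c1 | intermediate
6 | 2-(2,6-dibromo-4-methoxyphenyl)-2-(3,5-dimethoxyphenyl)-1-(4-methoxyphenyl)ethan-1-one (racemic, not isolated) | COc1ccc(cc1)C(=O)C(c1cc(OC)cc(OC)c1)c1c(Br)cc(OC)cc1Br | intermediate
7 | 4-bromo-3-(3,5-dimethoxyphenyl)-6-methoxy-2-(4-methoxyphenyl)-1-benzofuran | COc1ccc(cc1)-c1oc2cc(OC)cc(Br)c2c1-c1cc(OC)cc(OC)c1 | intermediate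
8 | racemic trans-4-bromo-3-(3,5-dimethoxyphenyl)-6-methoxy-2-(4-methoxyphenyl)-2,3-dihydro-1-benzofuran (both enantiomers) | Brc1cc(OC)cc2c1[C@@H](c1cc(OC)cc(OC)c1)[C@H](c1ccc(OC)cc1)O2.Brc1cc(OC)cc2c1[C@H](c1cc(OC)cc(OC)c1)[C@@H](c1ccc(OC)cc1)O2 | intermediate
9 | (2R,3R)-4-bromo-3-(3,5-dimethoxyphenyl)-6-methoxy-2-(4-methoxyphenyl)-2,3-dihydro-1-benzofuran | Brc1cc(OC)cc2c1[C@@H](c1cc(OC)cc(OC)c1)[C@H](c1ccc(OC)cc1)O2 | intermediate
10 | 1-(4-methoxyphenyl)-2-(U3)ethan-1-one | COc1ccc(cc1)C(=O)Cc1cc(OC)cc2c1[C@@H](c1cc(OC)cc(OC)c1)[C@H](c1ccc(OC)cc1)O2 | intermediate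
11 | 2-(2,6-dibromo-4-methoxyphenyl)-1-(4-methoxyphenyl)-2-(U3)ethan-1-one (both epimers at the new carbon, not isolated) | COc1ccc(cc1)C(=O)C(c1c(Br)cc(OC)cc1Br)c1cc(OC)cc2c1[C@@H](c1cc(OC)cc(OC)c1)[C@H](c1ccc(OC)cc1)O2 | intermediate
12 | 4-bromo-6-methoxy-2-(4-methoxyphenyl)-3-(U3)-1-benzofuran | COc1ccc(cc1)-c1oc2cc(OC)cc(Br)c2c1-c1cc(OC)cc2c1[C@@H](c1cc(OC)cc(OC)c1)[C@H](c1ccc(OC)cc1)O2 | intermediate
13 | (2S,3S)-4-bromo-6-methoxy-2-(4-methoxyphenyl)-3-(U3)-2,3-dihydro-1-benzofuran | Brc1cc(OC)cc2c1[C@H](c1cc(OC)cc3c1[C@@H](c1cc(OC)cc(OC)c1)[C@H](c1ccc(OC)cc1)O3)[C@@H](c1ccc(OC)cc1)O2 | intermediate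
14 | 1-(4-methoxyphenyl)-2-(U2)ethan-1-one | COc1ccc(cc1)C(=O)Cc1cc(OC)cc2c1[C@H](c1cc(OC)cc3c1[C@@H](c1cc(OC)cc(OC)c1)[C@H](c1ccc(OC)cc1)O3)[C@@H](c1ccc(OC)cc1)O2 | intermediate
15 | 2-(2,6-dibromo-4-methoxyphenyl)-1-(4-methoxyphenyl)-2-(U2)ethan-1-one (both epimers at the new carbon, not isolated) | COc1ccc(cc1)C(=O)C(c1c(Br)cc(OC)cc1Br)c1cc(OC)cc2c1[C@H](c1cc(OC)cc3c1[C@@H](c1cc(OC)cc(OC)c1)[C@H](c1ccc(OC)cc1)O3)[C@@H](c1ccc(OC)cc1)O2 | intermediate
16 | 4-bromo-6-methoxy-2-(4-methoxyphenyl)-3-(U2)-1-benzofuran | COc1ccc(cc1)-c1oc2cc(OC)cc(Br)c2c1-c1cc(OC)cc2c1[C@H](c1cc(OC)cc3c1[C@@H](c1cc(OC)cc(OC)c1)[C@H](c1ccc(OC)cc1)O3)[C@@H](c1ccc(OC)cc1)O2 | intermediate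
17 | (2R,3R)-4-bromo-6-methoxy-2-(4-methoxyphenyl)-3-(U2)-2,3-dihydro-1-benzofuran | Brc1cc(OC)cc2c1[C@@H](c1cc(OC)cc3c1[C@H](c1cc(OC)cc4c1[C@@H](c1cc(OC)cc(OC)c1)[C@H](c1ccc(OC)cc1)O4)[C@@H](c1ccc(OC)cc1)O3)[C@H](c1ccc(OC)cc1)O2 | intermediate
18 | [(E)-2-(4-methoxyphenyl)ethenyl]boronic acid | COc1ccc(/C=C/B(O)O)cc1 | starting material
19 | (2R,3R)-6-methoxy-2-(4-methoxyphenyl)-4-[(E)-2-(4-methoxyphenyl)ethenyl]-3-(U2)-2,3-dihydro-1-benzofuran (nona-O-methyl miyabenol A) | COc1ccc(/C=C/c2cc(OC)cc3c2[C@@H](c2cc(OC)cc4c2[C@H](c2cc(OC)cc5c2[C@@H](c2cc(OC)cc(OC)c2)[C@H](c2ccc(OC)cc2)O5)[C@@H](c2ccc(OC)cc2)O4)[C@H](c2ccc(OC)cc2)O3)cc1 | intermediate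
20 | miyabenol A | Oc1ccc(/C=C/c2cc(O)cc3c2[C@@H](c2cc(O)cc4c2[C@H](c2cc(O)cc5c2[C@@H](c2cc(O)cc(O)c2)[C@H](c2ccc(O)cc2)O5)[C@@H](c2ccc(O)cc2)O4)[C@H](c2ccc(O)cc2)O3)cc1 | target

Total step count: 13. Longest linear sequence: 12 steps (step 2 or step 1, then steps 3 to 13).

Steps most likely to fail

Step 3 (and, with more hindrance, its repeats in steps 7 and 10). The cascade may stall after the C-arylation because oxidative addition and C–O reductive elimination at the doubly flanked ring are slow. At 110 °C the I-before-Br selectivity may also erode, or a second enolate arylation may consume the remaining bromide. The fallback sets out from 2 and 5 and decouples the two bond formations. The C-arylation is run alone at low temperature (Pd(OAc)2, P(tBu)3·HBF4, NaOtBu, THF, 40 °C), where only the C–I bond should react, and ketone 6 is isolated. The furan is then closed in a separate copper-catalysed Ullmann-type O-arylation of the enolate (CuCl, 1,10-phenanthroline, Cs2CO3, DMF, 100 °C), which cannot arylate carbon intermolecularly, and the route is rejoined at 7. No compound outside the list is made (F0).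

Step 8 (the same weakness recurs in step 11). Facial selectivity in the C3 protonation may be poor or run the wrong way, and the acid may cause reductive opening of p-methoxybenzylic C–O bonds by the silane. The fallback sets out from 9, sets C3 of unit 2 by catalyst control, and comes back at 13.
- Commercial 2-bromo-6-hydroxy-4-methoxybenzaldehyde is alkylated with 4-methoxybenzyl chloride (K2CO3, DMF) to 2-bromo-4-methoxy-6-[(4-methoxybenzyl)oxy]benzaldehyde F1.
- Bromide 9 is lithiated (n-BuLi, THF, −78 °C) and added to F1 to give the diaryl carbinol F2.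
- Dess–Martin periodinane gives the diaryl ketone F3.
- Hydrazine hydrate (AcOH, EtOH, reflux) gives the hydrazone F4.
- MnO2 in CH2Cl2 gives the diaryldiazomethane F5, which is not isolated.
- Rh2(S-PTAD)4, or its enantiomer if that is the one that delivers 3S, effects enantioselective carbene insertion into the benzylic C–H bond of the 4-methoxybenzyl ether and gives the 2,3-cis dihydrobenzofuran F6.
- Acid (CF3CO2H cat., CH2Cl2) epimerises C2 and gives trans compound 13.

Step 13. Acid-promoted Friedel–Crafts cyclisation of the stilbene onto ring B, HBr addition to the alkene, or incomplete cleavage of nine ethers may erode the last step. The fallback sets out from 17 and removes the methyl groups before the alkene exists.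
- BBr3 (CH2Cl2, −78 °C to rt) gives the octaphenol bromide F7.
- Ac2O and pyridine give the octaacetate F8.
- A Heck reaction with 4-ethenylphenyl acetate (Pd(OAc)2, P(o-tolyl)3, Et3N, DMF, 100 °C) gives miyabenol A nonaacetate F9.
- Mild methanolysis (K2CO3, MeOH, 0 °C) comes back to the route at 20.

Further compounds
F0 | step 3 | none | none
F1 | step 8 | 2-bromo-4-methoxy-6-[(4-methoxybenzyl)oxy]benzaldehyde | COc1ccc(COc2cc(OC)cc(Br)c2C=O)cc1
F2 | step 8 | {2-bromo-4-methoxy-6-[(4-methoxybenzyl)oxy]phenyl}(U3)methanol (both carbinol epimers) | COc1ccc(COc2cc(OC)cc(Br)c2C(O)c2cc(OC)cc3c2[C@@H](c2cc(OC)cc(OC)c2)[C@H](c2ccc(OC)cc2)O3)cc1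
F3 | step 8 | {2-bromo-4-methoxy-6-[(4-methoxybenzyl)oxy]phenyl}(U3)methanone | COc1ccc(COc2cc(OC)cc(Br)c2C(=O)c2cc(OC)cc3c2[C@@H](c2cc(OC)cc(OC)c2)[C@H](c2ccc(OC)cc2)O3)cc1
F4 | step 8 | hydrazone of F3 | COc1ccc(COc2cc(OC)cc(Br)c2C(=NN)c2cc(OC)cc3c2[C@@H](c2cc(OC)cc(OC)c2)[C@H](c2ccc(OC)cc2)O3)cc1
F5 | step 8 | {2-bromo-4-methoxy-6-[(4-methoxybenzyl)oxy]phenyl}(U3)diazomethane | COc1ccc(COc2cc(OC)cc(Br)c2C(=[N+]=[N-])c2cc(OC)cc3c2[C@@H](c2cc(OC)cc(OC)c2)[C@H](c2ccc(OC)cc2)O3)cc1
F6 | step 8 | (2R,3S)-4-bromo-6-methoxy-2-(4-methoxyphenyl)-3-(U3)-2,3-dihydro-1-benzofuran (2,3-cis) | Brc1cc(OC)cc2c1[C@H](c1cc(OC)cc3c1[C@@H](c1cc(OC)cc(OC)c1)[C@H](c1ccc(OC)cc1)O3)[C@H](c1ccc(OC)cc1)O2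
F7 | step 13 | octaphenol of 17 (all eight methyl ethers cleaved, C4–Br of ring A kept) | Brc1cc(O)cc2c1[C@@H](c1cc(O)cc3c1[C@H](c1cc(O)cc4c1[C@@H](c1cc(O)cc(O)c1)[C@H](c1ccc(O)cc1)O4)[C@@H](c1ccc(O)cc1)O3)[C@H](c1ccc(O)cc1)O2
F8 | step 13 | octaacetate of F7 | Brc1cc(OC(C)=O)cc2c1[C@@H](c1cc(OC(C)=O)cc3c1[C@H](c1cc(OC(C)=O)cc4c1[C@@H](c1cc(OC(C)=O)cc(OC(C)=O)c1)[C@H](c1ccc(OC(C)=O)cc1)O4)[C@@H](c1ccc(OC(C)=O)cc1)O3)[C@H](c1ccc(OC(C)=O)cc1)O2
F9 | step 13 | miyabenol A nonaacetate | CC(=O)Oc1ccc(/C=C/c2cc(OC(C)=O)cc3c2[C@@H](c2cc(OC(C)=O)cc4c2[C@H](c2cc(OC(C)=O)cc5c2[C@@H](c2cc(OC(C)=O)cc(OC(C)=O)c2)[C@H](c2ccc(OC(C)=O)cc2)O5)[C@@H](c2ccc(OC(C)=O)cc2)O4)[C@H](c2ccc(OC(C)=O)cc2)O3)cc1
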